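## Analysis of the target

The target 20 (C48H34O28) is a linear chain of eight benzene rings, lettered A to H, joined by seven diaryl ether oxygens and carrying 21 free phenolic hydroxyls. It has no stereocentre and no ring other than the eight benzenes.

In rings B to H, C1 is the carbon bonded to the ether oxygen that leads back towards ring A. Ring A is a 2,4,6-trihydroxyphenyl group. Ring B has OH at C3 and C4 and its onward ether oxygen at C5. Rings C, E and G have OH at C3, C4 and C5 and the onward ether oxygen at C6. Rings D and F have OH at C3 and C5 and the onward ether oxygen at C4. Ring H has OH at C3, C4 and C5.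

The feature on which the route is built: in every one of rings B to H, C4 (para to C1) carries oxygen and is flanked by oxygen-bearing C3 and C5. All seven rings are thus the same 1-aryloxy-3,4,5-trioxygenated benzene. In rings B, C, E, G and H this C4 oxygen is a free hydroxyl; in rings D and F it is the onward ether oxygen. The ring pairs C–D, E–F and G–H are in addition one and the same dimer, used three times.

The difficulty is that all seven C–O bonds join two electron-rich rings, and six of the seven ether oxygens sit on a carbon with two oxygenated neighbours. That is the worst case for metal-mediated etherification. The 28 oxygens must also be told apart without a long protecting-group sequence. The free pyrogallol- and hydroxyquinol-type rings are oxidised by air, quickly in base, so all hydroxyls stay masked until the last step and the last two steps avoid base and oxygen.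

## Retrosynthetic reasoning

**20 from 19.** The sixteen O–methyl bonds are cut last (Lewis-acid ether cleavage). Methyl ethers are chosen because the monomer 1 already carries them, so no protecting-group step is spent on them.

**19 from 17 (key disconnection).** The five C4–OH bonds of rings B, C, E, G and H are cut at once and replaced by C4–CHO bonds. In the forward direction a fivefold Baeyer–Villiger oxidation of the Dakin type turns five aryl–carbon bonds into aryl–oxygen bonds. The cut is made here because a formyl group at C4 is exactly what makes C1 of the same ring electrophilic. With it, every diaryl ether bond of pentaaldehyde 17 becomes an uncatalysed SNAr bond, and 17 becomes an oligomer of one monomer, 1 (seven times), plus 14.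

**17 from 16 and 13.** The ether bond between C5 of ring B and C1 of ring C is cut. The phenoxide of 16 must displace the single fluoride of 13, which is para to the formyl group of ring C.

**16 from 15, and 15 from 14 and 1.** The C5 hydroxyl of ring B comes from one of the two equivalent methoxy groups of 15, cleaved under chelation control by the neighbouring formyl group. The bond between ring A oxygen and C1 of ring B is an SNAr of hindered phenol 14 on 1.

**13 from 12, 12 from 8 and 11, 11 from 10, 10 from 8 and 9.** The two bonds from C4 oxygen of ring F to C1 of ring G and from C4 oxygen of ring D to C1 of ring E are cut. Each forward union needs a nucleophile whose own fluoride is inert. This is secured by keeping the formyl group of the fluorinated ring of 8 as an acetal (off) and hydrolysing it after the union (on). The chain therefore grows from ring H towards ring A, and all formyl groups on rings C, E, G and H survive to the key step.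

**8 and 9 from 6.** One dimer serves both roles. Oxidation of its only free formyl group gives the nucleophile 8 (used twice). Hydrolysis of its acetal gives the electrophile 9 (used once).

**6 from 5 and 1.** The bond from C6 oxygen of ring C (E, G) to C1 of ring D (F, H) is made once and used three times. The phenoxide of 5 attacks 1; the fluoride of 5 cannot react because its ring carries the acetal.

**5 from 2, and 2 from 1.** The extra C6 oxygen of rings C, E and G is put in by ortho-metalation, borylation and oxidation of acetal 2. Its only two ring hydrogens are equivalent and lie between fluorine and methoxy, so no regiochemical question arises.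

## Alternatives that were turned down

**Alternative 1: the textbook route, ring-by-ring copper-mediated Ullmann etherification.**
- Disconnection: each of the seven Ar–O bonds in turn, between a permethylated bromoarene and a phenol.
- Forward key step: CuI-catalysed coupling, for example of the ring G–H bromide A1 with a 2,6-dimethoxyphenol-type ring F phenol, repeated along the chain.
- Why turned down: every bromide is electron-rich and most are ortho-substituted, and most phenols are di-ortho-substituted. Oxidative addition and the C–O forming step are both slow, and reductive loss of bromine competes in each of seven couplings. The route also needs five or six different, orthogonally protected monomers, each a synthesis of its own, and an unmasking step between couplings. The count passes 25 steps without any convergence.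

**Alternative 2: biomimetic anodic C–O coupling of phenols.**
- Disconnection: the bond between C1 of a D/F/H-type ring and the oxygen of the neighbouring C/E/G ring, the C4 hydroxyl being the site of oxidation.
- Forward key step: anodic oxidation of a 2,6-dimethoxyphenol to its phenoxonium ion and capture at the para carbon by the oxygen of a second phenol, giving ethers of the type A2.
- Why turned down: the para position of such a phenoxonium ion is attacked by carbon of another phenol (C–C coupling) and by its own kind (poly(phenylene ether) formation) at least as readily as by a foreign phenol oxygen. The product A2 is more electron-rich than either partner and is oxidised further at the same potential. The ortho-linked bonds to C1 of rings C, E and G have no oxidisable para-hydroxy handle of this kind. Seven selective cross-couplings cannot be argued for.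

**Alternative 3: late aromatisation of a cyclohexane-1,3-dione for the rings whose ether carbon lies between two hydroxyls (A, D, F).**
- Disconnection: the hindered O–C bond, traced back to a carbene carbon.
- Forward key step: Rh2(OAc)4-catalysed O–H insertion of diazodione A3 into the neighbouring phenol to give aryloxydione A4, then dehydrogenation to the arene.
- Why turned down: the oxygen that rings A, D and F need at the carbon para to the ether sits beta to both carbonyl groups of A4. It is lost by E1cB elimination as soon as the ring is enolised, which gives the deoxy ring. The method also addresses only three of the seven ether bonds, offers nothing for the pentaoxygenated rings C, E and G, and adds an oxidation-level adjustment per ring.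

Key step: step 13

Assumption: the diaryl ether axes of the target rotate freely, so the SMILES without stereodescriptors defines it fully, and 4-fluoro-2,6-dimethoxybenzaldehyde (1) is taken as a catalogue compound.

## Route

Step 1
Reactants: 1 4-fluoro-2,6-dimethoxybenzaldehyde
Product: 2 2-(4-fluoro-2,6-dimethoxyphenyl)-5,5-dimethyl-1,3-dioxane
Conditions: 2,2-dimethylpropane-1,3-diol, p-TsOH·H2O (cat.), toluene, reflux, Dean–Stark
Reagents that add atoms: 2,2-dimethylpropane-1,3-diol, OCC(C)(C)CO
Why: Acid-catalysed acetalisation driven by azeotropic removal of water; the six-membered neopentyl acetal is chosen because it is stable to organolithium, carbonate base and buffered peracid and removes the acceptor character of the formyl group.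

Step 2
Reactants: 2 2-(4-fluoro-2,6-dimethoxyphenyl)-5,5-dimethyl-1,3-dioxane
Product: 5 3-(5,5-dimethyl-1,3-dioxan-2-yl)-6-fluoro-2,4-dimethoxyphenol, via aryllithium 3 (not isolated), via boronate 4 (not isolated)
Conditions: s-BuLi, TMEDA, THF, −78 °C; B(OMe)3, −78 → 0 °C; then 30% H2O2, aq. NaOH, 0 °C → rt
Reagents that add atoms: sec-butyllithium, CCC(C)[Li] (lithium of 3); trimethyl borate, COB(OC)OC (boron and two methoxy groups of 4); hydrogen peroxide, OO (hydroxyl oxygen of 5)
Why: Directed ortho-metalation: the two ring hydrogens of 2 are equivalent and lie between fluorine and methoxy, the most acidic kind of site, and at −78 °C the ortho-fluoroaryllithium should not yet lose LiF; borylation and alkaline peroxide oxidation (1,2-shift of aryl from boron to oxygen) should then give the phenol with the acetal untouched.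

Step 3
Reactants: 5 3-(5,5-dimethyl-1,3-dioxan-2-yl)-6-fluoro-2,4-dimethoxyphenol; 1 4-fluoro-2,6-dimethoxybenzaldehyde
Product: 6 4-[3-(5,5-dimethyl-1,3-dioxan-2-yl)-6-fluoro-2,4-dimethoxyphenoxy]-2,6-dimethoxybenzaldehyde
Conditions: Cs2CO3, DMSO, 100 °C
Reagents that add atoms: none
Why: SNAr: the phenoxide of 5 attacks the fluorine-bearing carbon of 1 and the Meisenheimer charge is taken up by the para formyl group; the fluoride of 5 itself stays inert because its ring carries an acetal instead of an acceptor, so no self-condensation is expected.

Step 4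
Reactants: 6 4-[3-(5,5-dimethyl-1,3-dioxan-2-yl)-6-fluoro-2,4-dimethoxyphenoxy]-2,6-dimethoxybenzaldehyde
Product: 8 4-[3-(5,5-dimethyl-1,3-dioxan-2-yl)-6-fluoro-2,4-dimethoxyphenoxy]-2,6-dimethoxyphenol, via formate 7 (not isolated)
Conditions: mCPBA, NaHCO3, CH2Cl2, 0 °C → rt; then K2CO3 (cat.), MeOH, rt, argon
Reagents that add atoms: 3-chloroperbenzoic acid, OOC(=O)c1cccc(Cl)c1 (the oxygen between ring and formyl carbon in 7, kept as the phenol oxygen of 8)
Why: Baeyer–Villiger oxidation of the Dakin type: the 2,6-dimethoxy-4-aryloxyphenyl group migrates to oxygen in preference to hydride, the buffer keeps the acid-labile acetal of the other ring intact, and mild methanolysis of the aryl formate frees the phenol that serves as nucleophile in steps 6 and 8.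

Step 5
Reactants: 6 4-[3-(5,5-dimethyl-1,3-dioxan-2-yl)-6-fluoro-2,4-dimethoxyphenoxy]-2,6-dimethoxybenzaldehyde
Product: 9 4-fluoro-3-(4-formyl-3,5-dimethoxyphenoxy)-2,6-dimethoxybenzaldehyde
Conditions: 1 M HCl, THF, rt
Reagents that add atoms: water, O
Why: Acid-catalysed acetal hydrolysis, fast for this electron-rich benzylic acetal; it restores the formyl group para to fluorine and so switches the fluoride on for SNAr.

Step 6
Reactants: 8 4-[3-(5,5-dimethyl-1,3-dioxan-2-yl)-6-fluoro-2,4-dimethoxyphenoxy]-2,6-dimethoxyphenol; 9 4-fluoro-3-(4-formyl-3,5-dimethoxyphenoxy)-2,6-dimethoxybenzaldehyde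
Product: 10 4-{4-[3-(5,5-dimethyl-1,3-dioxan-2-yl)-6-fluoro-2,4-dimethoxyphenoxy]-2,6-dimethoxyphenoxy}-3-(4-formyl-3,5-dimethoxyphenoxy)-2,6-dimethoxybenzaldehyde (rings E to H)
Conditions: Cs2CO3, DMSO, 110 °C
Reagents that add atoms: none
Why: SNAr: the electron-rich 2,6-dimethoxyphenoxide of 8 attacks the only activated C–F of 9 (para to formyl); the fluoride of 8 is switched off by its acetal, so the union should stop after one addition, and fluoride should be displaced far faster than the aryloxy group para to the other formyl group.

Step 7
Reactants: 10 the ring E to H acetal dialdehyde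
Product: 11 4-[4-(6-fluoro-3-formyl-2,4-dimethoxyphenoxy)-2,6-dimethoxyphenoxy]-3-(4-formyl-3,5-dimethoxyphenoxy)-2,6-dimethoxybenzaldehyde (rings E to H)
Conditions: 1 M HCl, THF, rt
Reagents that add atoms: water, O
Why: Acetal hydrolysis as in step 5; it switches on the fluoride of ring E while ethers and the two other aldehydes are unaffected.

Step 8
Reactants: 8 4-[3-(5,5-dimethyl-1,3-dioxan-2-yl)-6-fluoro-2,4-dimethoxyphenoxy]-2,6-dimethoxyphenol; 11 the ring E to H trialdehyde
Product: 12 hexamer of rings C to H: 11 in which the fluorine is replaced by the 4-[3-(5,5-dimethyl-1,3-dioxan-2-yl)-6-fluoro-2,4-dimethoxyphenoxy]-2,6-dimethoxyphenoxy group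
Conditions: Cs2CO3, DMSO, 110 °C
Reagents that add atoms: none
Why: Second use of the same SNAr union as step 6, with the same chemoselectivity argument (one activated fluoride in 11, dormant fluoride in 8).

Step 9
Reactants: 12 the ring C to H acetal trialdehyde
Product: 13 hexamer tetraaldehyde: 12 with the dioxanyl group replaced by formyl
Conditions: 1 M HCl, THF, rt
Reagents that add atoms: water, O
Why: Acetal hydrolysis as in steps 5 and 7; it switches on the fluoride of ring C for the last union.

Step 10
Reactants: 14 2,4,6-trimethoxyphenol; 1 4-fluoro-2,6-dimethoxybenzaldehyde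
Product: 15 2,6-dimethoxy-4-(2,4,6-trimethoxyphenoxy)benzaldehyde
Conditions: Cs2CO3, DMSO, 100 °C
Reagents that add atoms: none
Why: SNAr of a hindered but strongly nucleophilic phenoxide on the formyl-activated fluoride; it makes the ether bond on ring A, whose oxygen lies between two methoxy groups, without a metal catalyst.

Step 11
Reactants: 15 2,6-dimethoxy-4-(2,4,6-trimethoxyphenoxy)benzaldehyde
Product: 16 2-hydroxy-6-methoxy-4-(2,4,6-trimethoxyphenoxy)benzaldehyde
Conditions: BCl3, CH2Cl2, −78 → 0 °C; then H2O
Reagents that add atoms: none
Why: Chelation-controlled ether cleavage: BCl3 is held between the formyl oxygen and one of the two equivalent ortho methoxy oxygens and chloride removes that methyl group by SN2; the resulting boron chelate shuts off the second ortho site, and the unchelated methoxy groups of ring A should not react at this temperature.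

Step 12
Reactants: 16 2-hydroxy-6-methoxy-4-(2,4,6-trimethoxyphenoxy)benzaldehyde; 13 the ring C to H tetraaldehyde
Product: 17 octamer pentaaldehyde: 13 in which the fluorine is replaced by the 2-formyl-3-methoxy-5-(2,4,6-trimethoxyphenoxy)phenoxy group
Conditions: Cs2CO3, DMSO, 120 °C
Reagents that add atoms: none
Why: SNAr of the phenoxide of 16 on the single fluoride of 13, para to the formyl group of ring C; it closes the chain at the bond between C5 oxygen of ring B and C1 of ring C and leaves a formyl group on C4 of each of rings B, C, E, G and H.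

Step 13
Reactants: 17 the octamer pentaaldehyde
Product: 19 octamer pentaphenol: 17 with each of its five formyl groups replaced by hydroxyl (hexadeca-O-methyl ether of the target), via pentaformate 18 (not isolated)
Conditions: mCPBA (7.5 equiv), NaHCO3, CH2Cl2, 0 °C → rt; then Et3N, MeOH, rt, argon
Reagents that add atoms: 3-chloroperbenzoic acid, OOC(=O)c1cccc(Cl)c1 (the five oxygens inserted between ring and formyl carbon in 18, kept as the five phenol oxygens of 19)
Why: Fivefold Baeyer–Villiger oxidation of the Dakin type: the peracid adds to each formyl carbonyl to give a tetrahedral peroxy adduct, from which the aryl group shifts from carbon to oxygen with loss of 3-chlorobenzoate, giving an aryl formate that methanolysis converts to the phenol. The closest known reaction is the peracid conversion of 2,4,6-trialkoxybenzaldehydes into the corresponding phenols. No ring is closed and no stereocentre is formed; the step changes five aryl–carbon bonds into the five aryl–oxygen bonds at C4 of rings B, C, E, G and H. The step needs aryl rather than hydride migration at all five sites, which is secured because every formyl group sits between two oxygenated ortho carbons and para to an aryloxy oxygen, so each migrating ipso carbon is stabilised by three donors. The five sites share this environment and should react at similar rates, so no partly oxidised stage should accumulate. The step also needs the peracid to spare the formyl-free rings A, D and F; buffering, low temperature and a limited excess of peracid serve this, and each new phenol stays masked as its less electron-rich formate until the oxidant is gone. The formates are cleaved without strong base and under argon because the five 2,6-dioxygenated phenols of 19 are air-sensitive as phenoxides.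

Step 14
Reactants: 19 the octamer pentaphenol
Product: 20 the target, with rings A to H as defined in the analysis and 21 free hydroxyls
Conditions: BBr3 (excess), CH2Cl2, −78 °C → rt; then H2O; argon, degassed solvents
Reagents that add atoms: none
Why: Lewis-acid ether cleavage: BBr3 binds each methoxy oxygen and bromide removes the methyl group by SN2, while the diaryl ether bonds, with sp2 carbon on both sides, offer no such path and should stay; acidic, oxygen-free work-up protects the polyphenol.

## Compound list

1 | 4-fluoro-2,6-dimethoxybenzaldehyde | COc1cc(F)cc(OC)c1C=O | starting material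
2 | 2-(4-fluoro-2,6-dimethoxyphenyl)-5,5-dimethyl-1,3-dioxane | COc1cc(F)cc(OC)c1C1OCC(C)(C)CO1 | intermediate
3 | [3-(5,5-dimethyl-1,3-dioxan-2-yl)-6-fluoro-2,4-dimethoxyphenyl]lithium | COc1cc(F)c([Li])c(OC)c1C1OCC(C)(C)CO1 | intermediate (not isolated)
4 | dimethyl [3-(5,5-dimethyl-1,3-dioxan-2-yl)-6-fluoro-2,4-dimethoxyphenyl]boronate | COB(OC)c1c(F)cc(OC)c(C2OCC(C)(C)CO2)c1OC | intermediate (not isolated)
5 | 3-(5,5-dimethyl-1,3-dioxan-2-yl)-6-fluoro-2,4-dimethoxyphenol | COc1cc(F)c(O)c(OC)c1C1OCC(C)(C)CO1 | intermediate
6 | 4-[3-(5,5-dimethyl-1,3-dioxan-2-yl)-6-fluoro-2,4-dimethoxyphenoxy]-2,6-dimethoxybenzaldehyde | O=Cc1c(OC)cc(Oc2c(F)cc(OC)c(C3OCC(C)(C)CO3)c2OC)cc1OC | intermediate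
7 | 4-[3-(5,5-dimethyl-1,3-dioxan-2-yl)-6-fluoro-2,4-dimethoxyphenoxy]-2,6-dimethoxyphenyl formate | O=COc1c(OC)cc(Oc2c(F)cc(OC)c(C3OCC(C)(C)CO3)c2OC)cc1OC | intermediate (not isolated)
8 | 4-[3-(5,5-dimethyl-1,3-dioxan-2-yl)-6-fluoro-2,4-dimethoxyphenoxy]-2,6-dimethoxyphenol | Oc1c(OC)cc(Oc2c(F)cc(OC)c(C3OCC(C)(C)CO3)c2OC)cc1OC | intermediate
9 | 4-fluoro-3-(4-formyl-3,5-dimethoxyphenoxy)-2,6-dimethoxybenzaldehyde | O=Cc1c(OC)cc(Oc2c(F)cc(OC)c(C=O)c2OC)cc1OC | intermediate
10 | 4-{4-[3-(5,5-dimethyl-1,3-dioxan-2-yl)-6-fluoro-2,4-dimethoxyphenoxy]-2,6-dimethoxyphenoxy}-3-(4-formyl-3,5-dimethoxyphenoxy)-2,6-dimethoxybenzaldehyde (rings E to H) | O=Cc1c(OC)cc(Oc2c(Oc3c(OC)cc(Oc4c(F)cc(OC)c(C5OCC(C)(C)CO5)c4OC)cc3OC)cc(OC)c(C=O)c2OC)cc1OC | intermediate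
11 | 4-[4-(6-fluoro-3-formyl-2,4-dimethoxyphenoxy)-2,6-dimethoxyphenoxy]-3-(4-formyl-3,5-dimethoxyphenoxy)-2,6-dimethoxybenzaldehyde (rings E to H) | O=Cc1c(OC)cc(Oc2c(Oc3c(OC)cc(Oc4c(F)cc(OC)c(C=O)c4OC)cc3OC)cc(OC)c(C=O)c2OC)cc1OC | intermediate
12 | hexamer of rings C to H; ring C with fluorine at C1 and the dioxanyl acetal at C4, rings E, G, H with formyl at C4, all other ring oxygens as methyl ethers | O=Cc1c(OC)cc(Oc2c(Oc3c(OC)cc(Oc4c(Oc5c(OC)cc(Oc6c(F)cc(OC)c(C7OCC(C)(C)CO7)c6OC)cc5OC)cc(OC)c(C=O)c4OC)cc3OC)cc(OC)c(C=O)c2OC)cc1OC | intermediate
13 | hexamer tetraaldehyde of rings C to H; as 12 with formyl in place of the acetal | O=Cc1c(OC)cc(Oc2c(Oc3c(OC)cc(Oc4c(Oc5c(OC)cc(Oc6c(F)cc(OC)c(C=O)c6OC)cc5OC)cc(OC)c(C=O)c4OC)cc3OC)cc(OC)c(C=O)c2OC)cc1OC | intermediate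
14 | 2,4,6-trimethoxyphenol | COc1cc(OC)c(O)c(OC)c1 | starting material
15 | 2,6-dimethoxy-4-(2,4,6-trimethoxyphenoxy)benzaldehyde | O=Cc1c(OC)cc(Oc2c(OC)cc(OC)cc2OC)cc1OC | intermediate
16 | 2-hydroxy-6-methoxy-4-(2,4,6-trimethoxyphenoxy)benzaldehyde | O=Cc1c(O)cc(Oc2c(OC)cc(OC)cc2OC)cc1OC | intermediate
17 | octamer pentaaldehyde; formyl at C4 of rings B, C, E, G, H, sixteen methyl ethers | O=Cc1c(OC)cc(Oc2c(Oc3c(OC)cc(Oc4c(Oc5c(OC)cc(Oc6c(Oc7cc(Oc8c(OC)cc(OC)cc8OC)cc(OC)c7C=O)cc(OC)c(C=O)c6OC)cc5OC)cc(OC)c(C=O)c4OC)cc3OC)cc(OC)c(C=O)c2OC)cc1OC | intermediate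
18 | octamer pentaformate; formyloxy at C4 of rings B, C, E, G, H | O=COc1c(OC)cc(Oc2c(Oc3c(OC)cc(Oc4c(Oc5c(OC)cc(Oc6c(Oc7cc(Oc8c(OC)cc(OC)cc8OC)cc(OC)c7OC=O)cc(OC)c(OC=O)c6OC)cc5OC)cc(OC)c(OC=O)c4OC)cc3OC)cc(OC)c(OC=O)c2OC)cc1OC | intermediate (not isolated)
19 | octamer pentaphenol; hexadeca-O-methyl ether of the target with free OH at C4 of rings B, C, E, G, H | Oc1c(OC)cc(Oc2c(Oc3c(OC)cc(Oc4c(Oc5c(OC)cc(Oc6c(Oc7cc(Oc8c(OC)cc(OC)cc8OC)cc(OC)c7O)cc(OC)c(O)c6OC)cc5OC)cc(OC)c(O)c4OC)cc3OC)cc(OC)c(O)c2OC)cc1OC | intermediate
20 | CNP0175816.0, the octameric phlorotannin with rings A to H and 21 free hydroxyls | Oc1cc(O)c(Oc2cc(O)c(O)c(Oc3cc(O)c(O)c(O)c3Oc3cc(O)c(Oc4cc(O)c(O)c(O)c4Oc4cc(O)c(Oc5cc(O)c(O)c(O)c5Oc5cc(O)c(O)c(O)c5)c(O)c4)c(O)c3)c2)c(O)c1 | target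

## Step count and least certain steps

Total step count: 14. Longest linear sequence: 11 steps (steps 1, 2, 3, 4, 6, 7, 8, 9, 12, 13, 14).

**Step 13 (key step).** The most likely failure is attack of excess peracid on the three formyl-free, highly oxygenated rings A, D and F (ring hydroxylation and onward oxidation to quinones) while the slowest of the five formyl groups is still reacting. Hydride instead of aryl migration at one site would give a carboxylic acid. Both arise because five oxidations must finish in one pot on a very electron-rich molecule.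

The fallback spreads the oxidation over two stages and keeps ring A away from most of the peracid. It sets out from 12. Threefold buffered Baeyer–Villiger oxidation and methanolysis should give the hexamer triphenol F1 with its acetal intact. Methylation (MeI, K2CO3, DMF) should give the hexamer tri-O-methyl ether F2. Acetal hydrolysis (1 M HCl, THF) should give the hexamer monoaldehyde F3, whose fluoride is now activated. SNAr with 16 (Cs2CO3, DMSO) should give the octamer dialdehyde F4, with formyl groups only on rings B and C. Twofold Baeyer–Villiger oxidation and methanolysis should give the octamer diphenol F5, and BBr3 cleavage of its nineteen methyl ethers comes back to the route at 20.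

**Step 12.** The phenoxide of 16 is a weak nucleophile because its charge is shared with the ortho formyl group. Slow substitution at the crowded fluoride of a hexamer would give time for exchange of the aryloxy groups that sit para to formyl groups elsewhere in 13.

The fallback uses the same on/off switch on the nucleophile. It sets out from 16. Acetalisation with 2,2-dimethylpropane-1,3-diol (p-TsOH, toluene, Dean–Stark) should give the ring A–B acetal phenol F6, an ordinary electron-rich phenoxide precursor. SNAr with 13 should give the octamer tetraaldehyde monoacetal F7, and hydrolysis (1 M HCl, THF) comes back to the route at 17.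

**Step 6 (the same holds for step 8).** A di-ortho-substituted phenoxide on a two-ring nucleophile has to attack a carbon that already has an aryloxy neighbour. Steric retardation may allow aryloxide exchange or displacement of a methoxy group ortho to formyl to compete.

The fallback makes the hindered oxygen–carbon bond with a small nucleophile and moves the other bond to copper catalysis. It sets out from 9. SNAr with commercial 4-bromo-2,6-dimethoxyphenol, used in excess (Cs2CO3, DMSO), should give the trimer bromide F8. Coupling of F8 with phenol 5 (CuI, picolinic acid, K3PO4, DMSO, 90 °C) comes back to the route at 10. The bromide of F8 is unhindered and the fluoride of 5 is inert to copper.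

**Step 2.** The ortho-fluoroaryllithium 3 may lose LiF to an aryne before it is borylated, or the base may attack the acetal position; either lowers the return of 5.

The fallback avoids the aryllithium. It sets out from 2. Electrophilic bromination (NBS, NaHCO3, MeCN, 0 °C) at the only kind of free ring position should give the bromoacetal F9. Hydroxylation (Pd2(dba)3, t-BuXPhos, KOH, dioxane–water, 100 °C) comes back to the route at 5.

**Step 14.** Sixteen ether cleavages may stall when partly demethylated boron aryloxides precipitate, and the free polyphenol may be oxidised by air during isolation.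

The fallback changes how the product is isolated. It sets out from 19. After the BBr3 treatment the crude polyphenol is acetylated at once (Ac2O, pyridine) to give the target henicosaacetate F10, which is stable to air and can be purified on silica. Acid methanolysis (HCl in degassed MeOH) comes back to the route at 20.

## Further compounds

F1 | step 13 | hexamer triphenol of rings C to H (12 with hydroxyl in place of each formyl group, acetal kept) | Oc1c(OC)cc(Oc2c(Oc3c(OC)cc(Oc4c(Oc5c(OC)cc(Oc6c(F)cc(OC)c(C7OCC(C)(C)CO7)c6OC)cc5OC)cc(OC)c(O)c4OC)cc3OC)cc(OC)c(O)c2OC)cc1OC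
F2 | step 13 | hexamer tri-O-methyl ether (F1 with its three hydroxyls methylated) | COc1c(OC)cc(Oc2c(Oc3c(OC)cc(Oc4c(Oc5c(OC)cc(Oc6c(F)cc(OC)c(C7OCC(C)(C)CO7)c6OC)cc5OC)cc(OC)c(OC)c4OC)cc3OC)cc(OC)c(OC)c2OC)cc1OC
F3 | step 13 | hexamer monoaldehyde (F2 with formyl in place of the acetal) | COc1c(OC)cc(Oc2c(Oc3c(OC)cc(Oc4c(Oc5c(OC)cc(Oc6c(F)cc(OC)c(C=O)c6OC)cc5OC)cc(OC)c(OC)c4OC)cc3OC)cc(OC)c(OC)c2OC)cc1OC
F4 | step 13 | octamer dialdehyde (formyl at C4 of rings B and C only, nineteen methyl ethers) | COc1c(OC)cc(Oc2c(Oc3c(OC)cc(Oc4c(Oc5c(OC)cc(Oc6c(Oc7cc(Oc8c(OC)cc(OC)cc8OC)cc(OC)c7C=O)cc(OC)c(C=O)c6OC)cc5OC)cc(OC)c(OC)c4OC)cc3OC)cc(OC)c(OC)c2OC)cc1OC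
F5 | step 13 | octamer diphenol (free OH at C4 of rings B and C, nineteen methyl ethers) | COc1c(OC)cc(Oc2c(Oc3c(OC)cc(Oc4c(Oc5c(OC)cc(Oc6c(Oc7cc(Oc8c(OC)cc(OC)cc8OC)cc(OC)c7O)cc(OC)c(O)c6OC)cc5OC)cc(OC)c(OC)c4OC)cc3OC)cc(OC)c(OC)c2OC)cc1OC
F6 | step 12 | 2-(5,5-dimethyl-1,3-dioxan-2-yl)-3-methoxy-5-(2,4,6-trimethoxyphenoxy)phenol | COc1cc(Oc2c(OC)cc(OC)cc2OC)cc(O)c1C1OCC(C)(C)CO1
F7 | step 12 | octamer tetraaldehyde monoacetal (17 with the formyl group of ring B as its 5,5-dimethyl-1,3-dioxane acetal) | O=Cc1c(OC)cc(Oc2c(Oc3c(OC)cc(Oc4c(Oc5c(OC)cc(Oc6c(Oc7cc(Oc8c(OC)cc(OC)cc8OC)cc(OC)c7C9OCC(C)(C)CO9)cc(OC)c(C=O)c6OC)cc5OC)cc(OC)c(C=O)c4OC)cc3OC)cc(OC)c(C=O)c2OC)cc1OC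
F8 | step 6 | 4-(4-bromo-2,6-dimethoxyphenoxy)-3-(4-formyl-3,5-dimethoxyphenoxy)-2,6-dimethoxybenzaldehyde | O=Cc1c(OC)cc(Oc2c(Oc3c(OC)cc(Br)cc3OC)cc(OC)c(C=O)c2OC)cc1OC
F9 | step 2 | 2-(3-bromo-4-fluoro-2,6-dimethoxyphenyl)-5,5-dimethyl-1,3-dioxane | COc1cc(F)c(Br)c(OC)c1C1OCC(C)(C)CO1
F10 | step 14 | henicosaacetate of the target (all 21 hydroxyls as acetates) | CC(=O)Oc1cc(OC(C)=O)c(Oc2cc(OC(C)=O)c(OC(C)=O)c(Oc3cc(OC(C)=O)c(OC(C)=O)c(OC(C)=O)c3Oc3cc(OC(C)=O)c(Oc4cc(OC(C)=O)c(OC(C)=O)c(OC(C)=O)c4Oc4cc(OC(C)=O)c(Oc5cc(OC(C)=O)c(OC(C)=O)c(OC(C)=O)c5Oc5cc(OC(C)=O)c(OC(C)=O)c(OC(C)=O)c5)c(OC(C)=O)c4)c(OC(C)=O)c3)c2)c(OC(C)=O)c1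
A1 | alternative 1 | 1-bromo-3,4,5-trimethoxy-2-(3,4,5-trimethoxyphenoxy)benzene | COc1cc(Oc2c(Br)cc(OC)c(OC)c2OC)cc(OC)c1OC
A2 | alternative 2 | 2,6-dimethoxy-4-(2,3,4-trimethoxyphenoxy)phenol | COc1cc(Oc2ccc(OC)c(OC)c2OC)cc(OC)c1O
A3 | alternative 3 | 2-diazo-5-methoxycyclohexane-1,3-dione | COC1CC(=O)C(=[N+]=[N-])C(=O)C1
A4 | alternative 3 | 5-methoxy-2-(3,4,5-trimethoxyphenoxy)cyclohexane-1,3-dione | COC1CC(=O)C(Oc2cc(OC)c(OC)c(OC)c2)C(=O)C1
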